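3 questions stand here, and one rule serves them: once we know how much right-handed substrate is left, the left-handed substrate left follows, and the excess with it.

in all of them: left-handed substrate 10 mM; right-handed substrate 10 mM; precatalyst 0.1 mol%

| run | solid reagent | remark | time |
|---|---|---|---|
| delta | 0.75 equiv | run made earlier |  |
| beta | 3 equiv | run made earlier |  |
| Saturday's | 1.50 equiv |  | 6.0 h |
| Tuesday's | 1.50 equiv |  | 10 h |

- delta (time / h: right-handed substrate / %, left-handed substrate / %): 1.00: 50.1, 49.1; 2.00: 48.5, 44.6; 3.00: 48.4, 40.9; 4.00: 44.2, 36.2; 5.00: 42.6, 32.4; 6.00: 42.0, 30.4; 8.00: 41.6, 28.9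
- beta (time / h: right-handed substrate / %, left-handed substrate / %): 0.500: 48.6, 50.7; 0.833: 47.6, 50.6; 1.33: 48.8, 48.2; 2.00: 48.9, 46.5; 3.00: 44.2, 41.3; 5.00: 42.2, 29.7; 8.00: 33.0, 14.5

(scatter of a reading: 1 percentage point)

- free catalyst is single-handed; left-handed substrate and right-handed substrate are mirror images of each other, charged as a racemate, each of them at the stated concentration
- solid reagent is a solid; its amount is given per volume of the solution
- at the start none of the solid reagent is in solution
- an excess is the difference of the two amounts in percent of their sum
- an excess is below zero if the other one leads

1. which of the two ends with the higher excess of right-handed substrate over left-handed substrate among what is left of the two ("neither" if they lie within 2 percentage points) (Saturday's / Tuesday's / neither)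
2. excess of right-handed substrate over left-handed substrate among what is left of the two at the end, Saturday's
3. excess of right-handed substrate over left-handed substrate among what is left of the two at the end, Tuesday's

We work with the fraction left of each substrate's own charge, and each substrate was half of what was charged. At the last beta reading, the logarithm of the left-handed fraction divided by that of the right-handed is 2.98. This ratio is the selectivity factor, s. The delta run gives 2.98 with a quarter of the solid reagent, so we take the left-handed fraction as the right-handed fraction raised to the power s.

For Saturday's, a straight line through the beta readings at 5.00 h and 8.00 h puts the right-handed fraction at 78.3 % at 6.0 h. That means 36.8 % of the two used. At 5.00 h delta had used 25.0 % against beta's 28.1 %, and that use, scaled to 1.50 equiv, is 50.0 %, which is more than the line asks of Saturday's. So we keep the line for Saturday's, and our excess there is 23.8 %.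

For Tuesday's, the same line carried to 10 h gives a right-handed fraction of 53.7 % and 65.3 % used. This is the weak link, since beta had 3 equiv, more than the 1.50 equiv of Tuesday's. We reforge it from delta, whose last two readings differ by 1.9 percentage points in total. Its 29.5 % used, scaled to 1.50 equiv, gives 59.0 %, which is less than the line. A right-handed fraction of 0.600 leaves 40.9 % of the two, which fits, and our excess for Tuesday's is 46.7 %.

The forecast says Tuesday's, with 23 % (19 % to 27 %) and 47 % (41 % to 52 %), on the ground that “each equiv delivers about 40 points”.

The flask gives 24.2 % for Saturday's and 48.2 % for Tuesday's, so Tuesday's leads.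

    partner + catalyst intermediate A → free catalyst + left-handed product (k = 32.0 M⁻¹ s⁻¹)
    free catalyst + left-handed substrate ⇌ catalyst intermediate A (K = 120 M⁻¹, k = 2100 M⁻¹ s⁻¹)
    partner + precatalyst → free catalyst + spent reagent (k = 0.0120 M⁻¹ s⁻¹)
    free catalyst + right-handed substrate ⇌ catalyst intermediate B (K = 100 M⁻¹, k = 1900 M⁻¹ s⁻¹)
    partner + catalyst intermediate B → free catalyst + right-handed product (k = 13.0 M⁻¹ s⁻¹)
    free catalyst ⇌ dormant form (K = 0.510, k = 9.30 × 10⁻⁵ s⁻¹)
    solid reagent ⇌ partner, rate k7*(cs7 - [partner]) while solid is left; crystals form when [partner] > cs7 (solubility = 5.90 mM, k = 0.00460 s⁻¹)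

The flask of Saturday's left until 15 h stands at 60.1 %, above the 52 % that the forecast allowed Tuesday's at 10 h, with 69.5 % of the two in product, more than our 59.0 %. In Tuesday's, s turns 58 % of right-handed substrate left into 19.7 % of left-handed, and the flask holds 20 %. In that later flask it turns 49 % into 11.8 %, and the flask holds 12 %.

Readings and results were computed for an exercise; the scatter is artificial.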